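**Strategy.** Everything rests on forming the benzene ring of the resorcylate unit last. Ring carbons C1 (ester-bearing) and C6 (bearing the CH2 arm) are the two alkyne carbons of a fully acylated hex-2-ynoate; C2–C5 with the oxygens on C2 and C4 come from an acetoacetate-derived 1-methoxy-1,3-bis(silyloxy)diene. A single thermal [4+2] cycloaddition with eliminative aromatisation makes bonds C1–C2 and C5–C6 and reveals both phenols only after all four ester links exist, so the phenols never need protection and the crowded benzoate ester is prepared earlier as an ordinary alk-2-ynoate ester. The precursor is a linear tetraester ynoate with two benzyl ethers, which are removed at the end by neutral hydrogenolysis.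

Key step: step 13

Remark: units are called A (methyl 3-hydroxybutanoate, S), B (resorcylate with its 2-oxypropyl arm, R), C (3,4-dihydroxybutanoate, S) and D (3-hydroxybutanoyl, S); the geometry of the trisubstituted double bond of the silyloxy diene is left undefined because it is erased on aromatisation.

Remark: the ynoate precursor and the cycloaddition product agree with the target at every atom and stereocentre, so their structures are kept. Benzyl ethers are kept because neutral hydrogenolysis avoids acyl shift and lactonisation in unit C. The carboxyl of unit C is carried as a vinyl group, so it needs no protecting group.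

**Step 1**
Reactants: 1 (R)-pent-4-yn-2-ol
Product: 2 (R)-tert-butyldimethyl(pent-4-yn-2-yloxy)silane
Conditions: TBSCl, imidazole, DMF, 0 °C → rt
Reagents that add atoms: tert-butyldimethylsilyl chloride, CC(C)(C)[Si](C)(C)Cl
Why: Imidazole-promoted silyl ether formation masks the only O–H so that step 2 deprotonates the alkyne C–H alone, and the stereocentre is not touched.

**Step 2**
Reactants: 2 (R)-tert-butyldimethyl(pent-4-yn-2-yloxy)silane
Product: 4 (R)-5-[(tert-butyldimethylsilyl)oxy]hex-2-ynoic acid, via lithium acetylide 3 (not isolated)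
Conditions: n-BuLi, THF, −78 °C; CO2, −78 → 0 °C; then cold 1 M HCl
Reagents that add atoms: carbon dioxide, O=C=O
Why: Carboxylation of a lithium acetylide is the standard entry to alk-2-ynoic acids, and the TBS ether should tolerate n-BuLi at −78 °C and a brief cold acidification.

**Step 3**
Reactants: 4 (R)-5-[(tert-butyldimethylsilyl)oxy]hex-2-ynoic acid; 5 methyl (S)-3-hydroxybutanoate
Product: 6 methyl (S)-3-{[(R)-5-[(tert-butyldimethylsilyl)oxy]hex-2-ynoyl]oxy}butanoate
Conditions: DCC, DMAP (0.1 equiv), CH2Cl2, −20 → 0 °C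
Reagents that add atoms: none
Why: Steglich esterification acylates the secondary alcohol with retention, so the (S) centre of unit A comes unchanged from 5, while low temperature and little DMAP limit conjugate addition to the activated ynoate.

**Step 4**
Reactants: 6 methyl (S)-3-{[(R)-5-[(tert-butyldimethylsilyl)oxy]hex-2-ynoyl]oxy}butanoate
Product: 7 methyl (S)-3-{[(R)-5-hydroxyhex-2-ynoyl]oxy}butanoate
Conditions: HF·pyridine, pyridine, THF, 0 °C → rt
Reagents that add atoms: none
Why: Buffered fluoride desilylation should cleave the TBS ether under weakly acidic conditions that spare both esters and the triple bond, and the freed 5-OH cannot cyclise onto the linear ynoate.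

**Step 5**
Reactants: 5 methyl (S)-3-hydroxybutanoate
Product: 8 methyl (S)-3-(benzyloxy)butanoate
Conditions: BnOC(=NH)CCl3, TfOH (cat.), CH2Cl2/cyclohexane, 0 °C → rt
Reagents that add atoms: benzyl 2,2,2-trichloroacetimidate, N=C(OCc1ccccc1)C(Cl)(Cl)Cl
Why: Acid-catalysed O-benzylation with a trichloroacetimidate avoids the base that would cause retro-aldol cleavage or elimination of the β-hydroxy ester, so the (S) centre is retained.

**Step 6**
Reactants: 8 methyl (S)-3-(benzyloxy)butanoate
Product: 9 (S)-3-(benzyloxy)butanoic acid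
Conditions: LiOH·H2O, THF/H2O, 0 °C → rt; then 1 M HCl
Reagents that add atoms: lithium hydroxide, [Li+].[OH-]
Why: Mild saponification cleaves the methyl ester at the acyl–oxygen bond without touching the stereocentre, and the low temperature should keep E1cB loss of benzyl alcohol negligible.

**Step 7**
Reactants: 10 (S)-2-[(benzyloxy)methyl]oxirane ((S)-benzyl glycidyl ether)
Product: 11 (S)-1-(benzyloxy)pent-4-en-2-ol
Conditions: CH2=CHMgBr, CuI (10 mol%), THF, −40 → −20 °C; aq. NH4Cl
Reagents that add atoms: vinylmagnesium bromide, C=C[Mg]Br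
Why: Copper-catalysed Grignard opening of a terminal epoxide proceeds by SN2 attack at the unsubstituted CH2, so the epoxide stereocentre is untouched and becomes C3 of unit C, with the vinyl group as a masked carboxyl.

**Step 8**
Reactants: 11 (S)-1-(benzyloxy)pent-4-en-2-ol; 9 (S)-3-(benzyloxy)butanoic acid
Product: 12 (S)-1-(benzyloxy)pent-4-en-2-yl (S)-3-(benzyloxy)butanoate
Conditions: DCC, DMAP (cat.), CH2Cl2, 0 °C → rt
Reagents that add atoms: none
Why: Steglich esterification joins units D and C at O3 with retention at both stereocentres, at a stage where unit C has no carboxyl group that would need protection.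

**Step 9**
Reactants: 12 (S)-1-(benzyloxy)pent-4-en-2-yl (S)-3-(benzyloxy)butanoate
Product: 14 (S)-4-(benzyloxy)-3-{[(S)-3-(benzyloxy)butanoyl]oxy}butanoic acid, via aldehyde 13 (not isolated)
Conditions: O3, MeCN/H2O (9:1), 0 °C; then NaClO2, NaH2PO4, 0 °C → rt
Reagents that add atoms: ozone, [O-][O+]=O; sodium chlorite, [Na+].[O-]Cl=O; water, O (may supply the carbonyl oxygen when the carbonyl oxide fragment is hydrated)
Why: Ozonolysis in aqueous acetonitrile gives the aldehyde directly and a Pinnick-type chlorite oxidation in the same flask should convert it into the acid, the hydrogen peroxide from the first stage scavenging hypochlorite; the terminal alkene reacts with ozone far faster than the benzyl ethers, and the weakly acidic medium avoids β-elimination of the acyloxy group.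

**Step 10**
Reactants: 7 methyl (S)-3-{[(R)-5-hydroxyhex-2-ynoyl]oxy}butanoate; 14 (S)-4-(benzyloxy)-3-{[(S)-3-(benzyloxy)butanoyl]oxy}butanoic acid
Product: 15 methyl (S)-3-{[(R)-5-({(S)-4-(benzyloxy)-3-{[(S)-3-(benzyloxy)butanoyl]oxy}butanoyl}oxy)hex-2-ynoyl]oxy}butanoate
Conditions: DCC, DMAP (0.1 equiv), CH2Cl2, −20 → 0 °C
Reagents that add atoms: none
Why: Steglich esterification of the secondary alcohol of 7 with retention at C5 of the hexynoate completes the tetraester chain, low temperature and little DMAP suppressing β-elimination from the activated 3-acyloxy acid and amine-induced isomerisation of the ynoate.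

**Step 11**
Reactants: 16 methyl acetoacetate
Product: 17 methyl 3-(trimethylsilyloxy)but-2-enoate (E/Z mixture)
Conditions: TMSCl, Et3N, hexane, rt
Reagents that add atoms: chlorotrimethylsilane, C[Si](C)(C)Cl
Why: O-silylation of the enolised β-keto ester (silyl enol ether formation) gives the vinylogous ester needed for γ-deprotonation.

**Step 12**
Reactants: 17 methyl 3-(trimethylsilyloxy)but-2-enoate
Product: 19 1-methoxy-1,3-bis(trimethylsilyloxy)buta-1,3-diene, via lithium dienolate 18 (not isolated)
Conditions: LDA, THF, −78 °C; TMSCl, −78 → 0 °C; non-aqueous work-up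
Reagents that add atoms: chlorotrimethylsilane, C[Si](C)(C)Cl
Why: Kinetic γ-deprotonation with LDA followed by O-silylation of the dienolate (silyl ketene acetal formation) gives the bis(silyloxy)diene, which is used without aqueous work-up because it hydrolyses readily.

**Step 13**
Reactants: 15 methyl (S)-3-{[(R)-5-({(S)-4-(benzyloxy)-3-{[(S)-3-(benzyloxy)butanoyl]oxy}butanoyl}oxy)hex-2-ynoyl]oxy}butanoate; 19 1-methoxy-1,3-bis(trimethylsilyloxy)buta-1,3-diene
Product: 22 methyl (S)-3-{[2-((R)-2-{[(S)-4-(benzyloxy)-3-{[(S)-3-(benzyloxy)butanoyl]oxy}butanoyl]oxy}propyl)-4,6-dihydroxybenzoyl]oxy}butanoate, via cyclohexa-1,4-diene cycloadduct 20 (not isolated), via bis(trimethylsilyl) aryl ether 21 (not isolated)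
Conditions: 19 (4 equiv), PhMe, 120 °C, sealed tube; then 1 M HCl, THF, 0 °C
Reagents that add atoms: none
Why: The electron-rich diene 19 and the electron-poor triple bond of 15 should combine in a concerted but asynchronous normal-demand Diels–Alder reaction in which bonding of the CH2 terminus of the diene to the ynoate β-carbon runs ahead of bonding of the ketene-acetal carbon to the α-carbon, after which cycloadduct 20 aromatises by 1,4-elimination of methanol and dilute acid cleaves the two aryl silyl ethers of 21. The closest known reaction type is the cycloaddition of 1-alkoxy-1,3-bis(silyloxy)buta-1,3-dienes to alk-2-ynoates, which delivers 6-substituted 2,4-dihydroxybenzoates. The benzene ring is closed intermolecularly as a [4π+2π] annulation that makes ring bonds C1–C2 and C5–C6 in one operation, so no separate cyclisation mode has to be chosen. No lasting stereocentre is created, since the ketal carbon of 20 is destroyed on aromatisation and the four existing centres are remote from any reacting site. The step needs regioselectivity, which follows from matching the largest HOMO coefficient of the diene (its CH2 terminus) with the largest LUMO coefficient of the ynoate (the β-carbon) and places the ester between a hydroxyl and the CH2 arm. It also needs chemoselectivity, which is secured because the triple bond is the only dienophile in 15 and the neutral thermal conditions leave the four alkyl ester links and both benzyl ethers untouched.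

**Step 14**
Reactants: 22 di-O-benzyl derivative of the target
Product: 23 methyl (S)-3-{[2,4-dihydroxy-6-((R)-2-{[(S)-4-hydroxy-3-{[(S)-3-hydroxybutanoyl]oxy}butanoyl]oxy}propyl)benzoyl]oxy}butanoate
Conditions: H2 (1 atm), 10% Pd/C, EtOAc, rt
Reagents that add atoms: none
Why: Heterogeneous catalytic hydrogenolysis should remove both benzyl ethers under neutral conditions, which avoids acyl shift from O3 to the freed primary O4 of unit C and γ-lactonisation, while the arene, the esters and the non-benzylic C–O bond of the 2-acyloxypropyl arm are inert.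

**Compound list**

1 | (R)-pent-4-yn-2-ol | C[C@@H](O)CC#C | starting material
2 | (R)-tert-butyldimethyl(pent-4-yn-2-yloxy)silane | C[C@@H](O[Si](C)(C)C(C)(C)C)CC#C | intermediate
3 | lithium acetylide of 2, (R)-[4-(tert-butyldimethylsilyloxy)pent-1-yn-1-yl]lithium | C[C@@H](O[Si](C)(C)C(C)(C)C)CC#C[Li] | intermediate (not isolated)
4 | (R)-5-[(tert-butyldimethylsilyl)oxy]hex-2-ynoic acid | C[C@@H](O[Si](C)(C)C(C)(C)C)CC#CC(=O)O | intermediate
5 | methyl (S)-3-hydroxybutanoate | C[C@H](O)CC(=O)OC | starting material
6 | methyl (S)-3-{[(R)-5-[(tert-butyldimethylsilyl)oxy]hex-2-ynoyl]oxy}butanoate | COC(=O)C[C@H](C)OC(=O)C#CC[C@@H](C)O[Si](C)(C)C(C)(C)C | intermediate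
7 | methyl (S)-3-{[(R)-5-hydroxyhex-2-ynoyl]oxy}butanoate | COC(=O)C[C@H](C)OC(=O)C#CC[C@@H](C)O | intermediate
8 | methyl (S)-3-(benzyloxy)butanoate | COC(=O)C[C@H](C)OCc1ccccc1 | intermediate
9 | (S)-3-(benzyloxy)butanoic acid | OC(=O)C[C@H](C)OCc1ccccc1 | intermediate
10 | (S)-2-[(benzyloxy)methyl]oxirane ((S)-benzyl glycidyl ether) | C1[C@@H](COCc2ccccc2)O1 | starting material
11 | (S)-1-(benzyloxy)pent-4-en-2-ol | C=CC[C@@H](COCc1ccccc1)O | intermediate
12 | (S)-1-(benzyloxy)pent-4-en-2-yl (S)-3-(benzyloxy)butanoate | C=CC[C@@H](COCc1ccccc1)OC(=O)C[C@H](C)OCc1ccccc1 | intermediate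
13 | (S)-1-(benzyloxy)-4-oxobutan-2-yl (S)-3-(benzyloxy)butanoate | O=CC[C@@H](COCc1ccccc1)OC(=O)C[C@H](C)OCc1ccccc1 | intermediate (not isolated)
14 | (S)-4-(benzyloxy)-3-{[(S)-3-(benzyloxy)butanoyl]oxy}butanoic acid | OC(=O)C[C@@H](COCc1ccccc1)OC(=O)C[C@H](C)OCc1ccccc1 | intermediate
15 | methyl (S)-3-{[(R)-5-({(S)-4-(benzyloxy)-3-{[(S)-3-(benzyloxy)butanoyl]oxy}butanoyl}oxy)hex-2-ynoyl]oxy}butanoate | COC(=O)C[C@H](C)OC(=O)C#CC[C@@H](C)OC(=O)C[C@@H](COCc1ccccc1)OC(=O)C[C@H](C)OCc1ccccc1 | intermediate
16 | methyl acetoacetate | COC(=O)CC(C)=O | starting material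
17 | methyl 3-(trimethylsilyloxy)but-2-enoate (E/Z mixture) | COC(=O)C=C(C)O[Si](C)(C)C | intermediate
18 | lithium dienolate of 17, lithium 1-methoxy-3-(trimethylsilyloxy)buta-1,3-dien-1-olate | [Li]OC(OC)=CC(=C)O[Si](C)(C)C | intermediate (not isolated)
19 | 1-methoxy-1,3-bis(trimethylsilyloxy)buta-1,3-diene (E/Z mixture) | COC(O[Si](C)(C)C)=CC(=C)O[Si](C)(C)C | intermediate
20 | cycloadduct of 15 and 19, a 2-alkyl-6-methoxy-4,6-bis(trimethylsilyloxy)cyclohexa-1,4-diene-1-carboxylate (both epimers at the ketal carbon) | COC(=O)C[C@H](C)OC(=O)C1=C(C[C@@H](C)OC(=O)C[C@@H](COCc2ccccc2)OC(=O)C[C@H](C)OCc2ccccc2)CC(O[Si](C)(C)C)=CC1(OC)O[Si](C)(C)C | intermediate (not isolated)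
21 | 2,4-bis(trimethylsilyl) ether of 22 | COC(=O)C[C@H](C)OC(=O)c1c(O[Si](C)(C)C)cc(O[Si](C)(C)C)cc1C[C@@H](C)OC(=O)C[C@@H](COCc2ccccc2)OC(=O)C[C@H](C)OCc2ccccc2 | intermediate (not isolated)
22 | methyl (S)-3-{[2-((R)-2-{[(S)-4-(benzyloxy)-3-{[(S)-3-(benzyloxy)butanoyl]oxy}butanoyl]oxy}propyl)-4,6-dihydroxybenzoyl]oxy}butanoate | COC(=O)C[C@H](C)OC(=O)c1c(O)cc(O)cc1C[C@@H](C)OC(=O)C[C@@H](COCc2ccccc2)OC(=O)C[C@H](C)OCc2ccccc2 | intermediate
23 | methyl (S)-3-{[2,4-dihydroxy-6-((R)-2-{[(S)-4-hydroxy-3-{[(S)-3-hydroxybutanoyl]oxy}butanoyl]oxy}propyl)benzoyl]oxy}butanoate | COC(=O)C[C@H](C)OC(=O)c1c(O)cc(O)cc1C[C@@H](C)OC(=O)C[C@@H](CO)OC(=O)C[C@H](C)O | target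

**Step count.** Total: 14 steps. Longest linear sequence: 7 steps (1, 2, 3, 4, 10, 13, 14; the branch 5, 6, 8, 9, 10, 13, 14 is equally long).

**Steps most likely to fail**

1. Step 13. The acyclic diene may decompose on heating (silyl migration, oligomerisation) faster than it adds to the singly activated, β-alkyl-substituted triple bond, or aromatisation of the adduct may stay incomplete. The fallback replaces eliminative aromatisation by an Alder–Rickert sequence with a cyclic, s-cis-locked diene. Dimedone (commercial, CC1(C)CC(=O)CC(=O)C1) would be silylated with TMSCl/Et3N to 5,5-dimethyl-3-(trimethylsilyloxy)cyclohex-2-en-1-one F1 and then with LDA/TMSCl to 5,5-dimethyl-1,3-bis(trimethylsilyloxy)cyclohexa-1,3-diene F2. The fallback sets out from 15, which would be heated neat with F2 at about 140 °C. The 8,8-dimethyl-1,5-bis(trimethylsilyloxy)bicyclo[2.2.2]octa-2,5-diene-2-carboxylate adduct F3 should form with the same regiochemistry (unsubstituted diene terminus to the ynoate β-carbon) and lose 2-methylpropene by retro-[4+2]. This comes back to the route at 21, which the acid work-up of step 13 converts into 22.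

2. Step 10. The activated 3-acyloxy acid may undergo base-induced β-elimination of the unit-D carboxylate before the secondary alcohol attacks. The fallback attaches units C and D one after the other, so that every activated acid carries only a silyloxy or benzyloxy β-substituent. It sets out from 11, which would be silylated (TBSCl, imidazole) to (S)-{[1-(benzyloxy)pent-4-en-2-yl]oxy}(tert-butyl)dimethylsilane F4. Ozonolysis in aqueous acetonitrile followed by chlorite, as in step 9, would give (S)-4-(benzyloxy)-3-[(tert-butyldimethylsilyl)oxy]butanal F5 in the flask and then (S)-4-(benzyloxy)-3-[(tert-butyldimethylsilyl)oxy]butanoic acid F6. Steglich coupling of F6 with 7 would give methyl (S)-3-{[(R)-5-({(S)-4-(benzyloxy)-3-[(tert-butyldimethylsilyl)oxy]butanoyl}oxy)hex-2-ynoyl]oxy}butanoate F7. HF·pyridine would free methyl (S)-3-{[(R)-5-{[(S)-4-(benzyloxy)-3-hydroxybutanoyl]oxy}hex-2-ynoyl]oxy}butanoate F8, and Steglich acylation of F8 with 9 comes back to the route at 15.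

3. Step 3. The carbodiimide-activated alkynoic acid may be consumed by N-acylurea formation or DMAP-initiated conjugate addition and oligomerisation before the secondary alcohol reacts. The fallback activates the alcohol instead of the acid. It sets out from 4, which would be combined with methyl (R)-3-hydroxybutanoate (commercial enantiomer of 5, C[C@@H](O)CC(=O)OC), PPh3 and DIAD in toluene at 0 °C. The Mitsunobu reaction, with SN2 inversion at the carbinol carbon, should give the (S)-ester and comes back to the route at 6. This fallback makes no compound outside the list (F0).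

**Further compounds**

F1 | step 13 | 5,5-dimethyl-3-(trimethylsilyloxy)cyclohex-2-en-1-one | CC1(C)CC(=O)C=C(O[Si](C)(C)C)C1
F2 | step 13 | 5,5-dimethyl-1,3-bis(trimethylsilyloxy)cyclohexa-1,3-diene | CC1(C)CC(O[Si](C)(C)C)=CC(O[Si](C)(C)C)=C1
F3 | step 13 | adduct of 15 and F2, a 3-alkyl-8,8-dimethyl-1,5-bis(trimethylsilyloxy)bicyclo[2.2.2]octa-2,5-diene-2-carboxylate (bridgehead diastereomers) | COC(=O)C[C@H](C)OC(=O)C1=C(C[C@@H](C)OC(=O)C[C@@H](COCc3ccccc3)OC(=O)C[C@H](C)OCc3ccccc3)C2C(O[Si](C)(C)C)=CC1(O[Si](C)(C)C)CC2(C)C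
F4 | step 10 | (S)-{[1-(benzyloxy)pent-4-en-2-yl]oxy}(tert-butyl)dimethylsilane | C=CC[C@@H](COCc1ccccc1)O[Si](C)(C)C(C)(C)C
F5 | step 10 | (S)-4-(benzyloxy)-3-[(tert-butyldimethylsilyl)oxy]butanal | O=CC[C@@H](COCc1ccccc1)O[Si](C)(C)C(C)(C)C
F6 | step 10 | (S)-4-(benzyloxy)-3-[(tert-butyldimethylsilyl)oxy]butanoic acid | OC(=O)C[C@@H](COCc1ccccc1)O[Si](C)(C)C(C)(C)C
F7 | step 10 | methyl (S)-3-{[(R)-5-({(S)-4-(benzyloxy)-3-[(tert-butyldimethylsilyl)oxy]butanoyl}oxy)hex-2-ynoyl]oxy}butanoate | COC(=O)C[C@H](C)OC(=O)C#CC[C@@H](C)OC(=O)C[C@@H](COCc1ccccc1)O[Si](C)(C)C(C)(C)C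
F8 | step 10 | methyl (S)-3-{[(R)-5-{[(S)-4-(benzyloxy)-3-hydroxybutanoyl]oxy}hex-2-ynoyl]oxy}butanoate | COC(=O)C[C@H](C)OC(=O)C#CC[C@@H](C)OC(=O)C[C@@H](COCc1ccccc1)O
F0 | step 3 | none | none
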